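**Retrosynthetic overview**

1. The target is 3-henicosyl-2-hydroxy-5-methoxy-1,4-benzoquinone (C1=O, C2–OH, C3–C21H43, C4=O, C5–OMe, C6–H; no stereocentre). The last disconnection is the O-methyl group, leading back to 3-henicosyl-2,5-dihydroxy-1,4-benzoquinone.
2. Enabling feature: every ring carbon except C3 and C6 carries oxygen. The quinone ring is therefore the enol form of a cyclohexane-1,2,4,5-tetraone, in which two malonyl-type three-carbon units (C2–C3–C4 and C5–C6–C1) are held together only by the two vicinal-dicarbonyl bonds C1–C2 and C4–C5.
3. Key disconnection: both of these bonds at once, a [3+3] union. The C2–C3–C4 unit is a bis-acyl cation equivalent, henicosyl(chlorocarbonyl)ketene; the C1–C6–C5 unit is a bis-acyl anion equivalent, dilithiated bis(1,3-dithian-2-yl)methane. All four oxygenated carbons arrive at the carbonyl level, so no redox step is needed afterwards.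
4. Ring order: the two 1,3-dithiane rings are bought ready-made and serve as temporary rings. The carbocycle is the only ring formed (step 4); the dithianes are removed in step 5 and the 5-OH is methylated in step 6.
5. The ketene is made in three steps from diethyl malonate and 1-bromohenicosane.

Key step: step 4

Remark: the target is treated as its 1,4-quinone tautomer, and 1-bromohenicosane and bis(1,3-dithian-2-yl)methane are taken as catalogue compounds.

**Route**

Step 1
Reactants: 1 diethyl malonate; 2 1-bromohenicosane
Product: 3 diethyl 2-henicosylmalonate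
Conditions: NaH (1.2 equiv), 1 (1.5 equiv), THF–DMF, 0 °C; then 2, 65 °C
Reagents that add atoms: none
Why: Malonic ester alkylation, in which the sodium enolate of 1 displaces bromide from the primary bromide 2 by SN2 and the excess of 1 suppresses dialkylation.

Step 2
Reactants: 3 diethyl 2-henicosylmalonate
Product: 4 2-henicosylmalonic acid
Conditions: KOH (4 equiv), EtOH–THF–H2O, 60 °C; then 2 M HCl, 0 °C, filtration
Reagents that add atoms: potassium hydroxide, [K+].[OH-]
Why: Saponification of both esters by acyl substitution with hydroxide, with cold acidification so that the free malonic acid is isolated without decarboxylation.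

Step 3
Reactants: 4 2-henicosylmalonic acid
Product: 6 2-henicosyl-3-oxoprop-2-enoyl chloride [henicosyl(chlorocarbonyl)ketene], via 2-henicosylmalonyl dichloride 5 (not isolated)
Conditions: SOCl2 (4 equiv), DMF (cat.), 60 °C; volatiles removed; then neat, 120 °C, slow argon stream at reduced pressure; used at once as a THF solution
Reagents that add atoms: thionyl chloride, O=S(Cl)Cl
Why: Acid chloride formation followed by thermal 1,2-elimination of HCl from the monosubstituted malonyl dichloride, the standard entry to (chlorocarbonyl)ketenes, which are stabilised against dimerisation by the conjugated acyl group.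

Step 4
Reactants: 6 2-henicosyl-3-oxoprop-2-enoyl chloride; 7 bis(1,3-dithian-2-yl)methane
Product: 10 15-henicosyl-1,5,9,13-tetrathiadispiro[5.1.5.3]hexadecane-14,16-dione, via dilithiated bis-dithiane 8 (not isolated), via lithium diketonate 9 (not isolated)
Conditions: 7, n-BuLi (2.1 equiv), THF, −30 °C; then 6 (1.0 equiv) in THF added slowly at −78 °C (about 0.02 M), −78 → 0 °C; 1 M HCl
Reagents that add atoms: none
Why: Proposed new method: the two 2-lithio-1,3-dithiane carbons of 8 are acyl anion equivalents for C1 and C5, and 6 is a henicosylmalonyl bis-acyl cation equivalent, so the first carbanion adds to the ketene carbon to give an enolate and the second attacks the neighbouring acyl chloride (directly or after loss of LiCl to the acylketene), forming C1–C2 and C4–C5 in one flask; the closest known reactions are the C-acylation of 2-lithio-1,3-dithianes by acid chlorides and esters, the ring closure of dilithiated bis(1,3-dithian-2-yl)alkanes with 1,3-dielectrophiles, and the use of (chlorocarbonyl)ketenes as 1,3-bis-acylating agents toward 1,3-dinucleophiles. The six-membered carbocycle closes by 6-exo attack of the second carbanion on the acyl carbon, helped by the two spiro-dithiane quaternary centres (Thorpe–Ingold effect). No stereocentre is created. The step needs 1:1 cross-annulation instead of proton transfer, oligomerisation or over-addition: proton transfer is excluded because C3 of 6 is sp2 and, unlike a malonic ester, carries no acidic hydrogen between the two acyl carbons, oligomerisation is held back by slow addition at high dilution, and over-addition is prevented because the product leaves the reaction as the unreactive lithium 1,3-diketonate 9.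

Step 5
Reactants: 10 15-henicosyl-1,5,9,13-tetrathiadispiro[5.1.5.3]hexadecane-14,16-dione
Product: 11 3-henicosyl-2,5-dihydroxy-1,4-benzoquinone
Conditions: PhI(OCOCF3)2 (3 equiv), MeCN–THF–H2O, 0 °C → rt
Reagents that add atoms: water, O
Why: Oxidative dethioketalisation with a trivalent iodine reagent (Stork–Zhao conditions), in which sulfur is oxidised and water adds to the thionium ion so that each spiro carbon is released as a ketone; the 3-henicosylcyclohexane-1,2,4,5-tetraone formed is simply the keto tautomer of 11 and should enolise to the dihydroxyquinone without any further oxidant.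

Step 6
Reactants: 11 3-henicosyl-2,5-dihydroxy-1,4-benzoquinone
Product: 12 3-henicosyl-2-hydroxy-5-methoxy-1,4-benzoquinone
Conditions: MeOH–CHCl3, H2SO4 (cat.), 50 °C, stopped at the mono-ether
Reagents that add atoms: methanol, CO
Why: Acid-catalysed addition–elimination of methanol on a vinylogous carboxylic acid (Fischer-type etherification of a hydroxyquinone), expected at the 5-OH because C5 is flanked by C6–H whereas C2 is shielded by the C3 chain, and because the 5-methyl ether can stay coplanar with the quinone.

**Compound list**

1 | diethyl malonate | CCOC(=O)CC(=O)OCC | starting material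
2 | 1-bromohenicosane | CCCCCCCCCCCCCCCCCCCCCBr | starting material
3 | diethyl 2-henicosylmalonate | CCCCCCCCCCCCCCCCCCCCCC(C(=O)OCC)C(=O)OCC | intermediate
4 | 2-henicosylmalonic acid | CCCCCCCCCCCCCCCCCCCCCC(C(=O)O)C(=O)O | intermediate
5 | 2-henicosylmalonyl dichloride | CCCCCCCCCCCCCCCCCCCCCC(C(=O)Cl)C(=O)Cl | intermediate
6 | 2-henicosyl-3-oxoprop-2-enoyl chloride [henicosyl(chlorocarbonyl)ketene] | CCCCCCCCCCCCCCCCCCCCCC(=C=O)C(=O)Cl | intermediate
7 | bis(1,3-dithian-2-yl)methane | C(C1SCCCS1)C1SCCCS1 | starting material
8 | 2,2'-methylenebis(2-lithio-1,3-dithiane) | [Li]C1(CC2([Li])SCCCS2)SCCCS1 | intermediate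
9 | lithium enolate (1,3-diketonate) of 10 | [Li+].CCCCCCCCCCCCCCCCCCCCCC1=C([O-])C2(SCCCS2)CC2(SCCCS2)C1=O | intermediate
10 | 15-henicosyl-1,5,9,13-tetrathiadispiro[5.1.5.3]hexadecane-14,16-dione (2-henicosylcyclohexane-1,3-dione with spiro-1,3-dithiane rings at C4 and C6) | CCCCCCCCCCCCCCCCCCCCCC1C(=O)C2(SCCCS2)CC2(SCCCS2)C1=O | intermediate
11 | 3-henicosyl-2,5-dihydroxy-1,4-benzoquinone | CCCCCCCCCCCCCCCCCCCCCC1=C(O)C(=O)C=C(O)C1=O | intermediate
12 | 3-henicosyl-2-hydroxy-5-methoxy-1,4-benzoquinone | CCCCCCCCCCCCCCCCCCCCCC1=C(O)C(=O)C=C(OC)C1=O | target

**Step count and risks**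

Total step count: 6. Longest linear sequence: 6 steps (1 → 3 → 4 → 6 → 10 → 11 → 12); compound 7 enters at step 4 as bought.

Steps most likely to fail:

Step 4. Intermolecular acylation, ketene self-condensation or quenching of the dianion may outrun the second, ring-closing C-acylation, so that open-chain or oligomeric material forms instead of the carbocycle. The fallback uses known chemistry and gives up the ring construction. It sets out from 2: commercial 1,2,4,5-tetramethoxybenzene is lithiated between two methoxy groups (n-BuLi, THF, 0 °C) and alkylated with 2 (HMPA, rt) to give 1-henicosyl-2,3,5,6-tetramethoxybenzene F1. Exhaustive ether cleavage (BBr3, CH2Cl2, −78 °C → rt) should give 3-henicosylbenzene-1,2,4,5-tetrol F2, which is expected to autoxidise on aerobic work-up (air, aqueous NaHCO3) to the dihydroxyquinone. The route is rejoined at 11.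

Step 5. The enolised 1,3-dione may be oxidised at C3 by the trivalent iodine reagent, or the second dithioketal, which sits next to a carbonyl group, may be unmasked only sluggishly. The fallback masks the enol first. It sets out from 10: acetylation (Ac2O, pyridine, DMAP) should give the enol acetate 15-henicosyl-16-oxo-1,5,9,13-tetrathiadispiro[5.1.5.3]hexadec-14-en-14-yl acetate F3. Dethioketalisation of this electron-poor enol ester (PhI(OCOCF3)2, aqueous MeCN) should give 2-acetoxy-3-henicosyl-5-hydroxy-1,4-benzoquinone F4, and methanolysis of the acetate (K2CO3, MeOH, 0 °C) returns to the route at 11.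

Step 6. Regiocontrol may be lost, or methylation may run on to the dimethyl ether before the mono-ether can be collected. The fallback reverses the logic: over-methylate, then remove the hindered ether. It sets out from 11: exhaustive methylation (Me2SO4, K2CO3, acetone, reflux) gives 3-henicosyl-2,5-dimethoxy-1,4-benzoquinone F5. Acid hydrolysis (70% HClO4, 1,4-dioxane, rt) is known in this quinone family to cleave selectively the twisted 2-methoxy group next to the alkyl chain, and returns to the route at 12.

**Further compounds**

F1 | step 4 | 1-henicosyl-2,3,5,6-tetramethoxybenzene | CCCCCCCCCCCCCCCCCCCCCc1c(OC)c(OC)cc(OC)c1OC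
F2 | step 4 | 3-henicosylbenzene-1,2,4,5-tetrol | CCCCCCCCCCCCCCCCCCCCCc1c(O)c(O)cc(O)c1O
F3 | step 5 | 15-henicosyl-16-oxo-1,5,9,13-tetrathiadispiro[5.1.5.3]hexadec-14-en-14-yl acetate | CCCCCCCCCCCCCCCCCCCCCC1=C(OC(C)=O)C2(SCCCS2)CC2(SCCCS2)C1=O
F4 | step 5 | 2-acetoxy-3-henicosyl-5-hydroxy-1,4-benzoquinone | CCCCCCCCCCCCCCCCCCCCCC1=C(OC(C)=O)C(=O)C=C(O)C1=O
F5 | step 6 | 3-henicosyl-2,5-dimethoxy-1,4-benzoquinone | CCCCCCCCCCCCCCCCCCCCCC1=C(OC)C(=O)C=C(OC)C1=O
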